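**Plan**

- Retrosynthesis: the two depside ester bonds are cut first (ring B carbonyl to O3 of ring A, ring C carbonyl to O4 of ring B). Ring B is then opened at C3–C4, and its chain is cut at the C1=C2 alkene (olefination) and at C1–C6 (alkylation).
- Enabling feature: ring B carries the carboxyl on C1, free hydroxyls on C3 and C5 and a different (acylated) oxygen on C4. It is therefore the double enol of a 4-alkoxycyclohex-1-ene-3,5-dione-1-carboxylate and can be folded from the open chain C3(ester)–C2=C1(CO2tBu)–C6H2–C5(=O)–C4H2–OPMB, which is already at the arene oxidation level.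
- Forward: the chain is assembled by etherification, phosphonate alkylation, olefination with methyl glyoxylate and alkene cleavage. Ring B is closed by the intramolecular Claisen condensation. O3/O5 are benzylated, O4 is unmasked and acylated with ring C, the ring B carboxyl is freed and esterified with a ring A phenol, and all protecting groups fall in one hydrogenolysis.
- Rings A and C come from gallic acid derivatives; only ring B is built.
- Stereochemistry: the target is achiral; the only stereo-element on the way is the (E)-alkene of the keto diester, set by the olefination.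

Key step: step 5

Remark: the racemic centres of two intermediates vanish later, and the E/Z outcome of the olefination is not critical, because the ring closure equilibrates the alkene through its dienolate.

**Route**

Step 1
Reactants: 1 4-methoxybenzyl alcohol; 2 3-chloro-2-(chloromethyl)prop-1-ene
Product: 3 1-({[2-(chloromethyl)prop-2-en-1-yl]oxy}methyl)-4-methoxybenzene
Conditions: NaH, THF, 0 °C; then added to 2 (3 equiv), Bu4NI (cat.), 0 °C to rt
Reagents that add atoms: none
Why: Williamson ether synthesis in which the alkoxide of 1 displaces one allylic chloride of the symmetrical dichloride, the excess of volatile 2 keeping the second substitution down.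

Step 2
Reactants: 4 tert-butyl diethylphosphonoacetate; 3 1-({[2-(chloromethyl)prop-2-en-1-yl]oxy}methyl)-4-methoxybenzene
Product: 5 tert-butyl 2-(diethoxyphosphoryl)-4-[(4-methoxybenzyloxy)methyl]pent-4-enoate (racemic)
Conditions: 4 (1.5 equiv), NaH (1.4 equiv), THF–DMF, 0 °C; then 3, NaI (cat.), rt to 50 °C
Reagents that add atoms: none
Why: SN2 C-alkylation of the sodium phosphonoacetate carbanion by an allylic chloride with Finkelstein activation, a standard entry to 2-substituted phosphonoacetates in which the excess of 4 suppresses double alkylation.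

Step 3
Reactants: 5 tert-butyl 2-(diethoxyphosphoryl)-4-[(4-methoxybenzyloxy)methyl]pent-4-enoate; 6 methyl glyoxylate (freshly distilled)
Product: 7 1-tert-butyl 4-methyl (E)-2-{2-[(4-methoxybenzyloxy)methyl]prop-2-en-1-yl}but-2-enedioate
Conditions: NaH (0.98 equiv), THF, 0 °C; then 6 (1.3 equiv), −78 to 0 °C
Reagents that add atoms: none
Why: Horner–Wadsworth–Emmons olefination of an α-branched phosphonoacetate with a very electrophilic aldehyde, expected to place CO2Me trans to CO2tBu and cis to the allyl arm, while the absence of surplus base should keep the skipped diene from moving into conjugation.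

Step 4
Reactants: 7 1-tert-butyl 4-methyl (E)-2-{2-[(4-methoxybenzyloxy)methyl]prop-2-en-1-yl}but-2-enedioate
Product: 8 1-tert-butyl 4-methyl (E)-2-[3-(4-methoxybenzyloxy)-2-oxopropyl]but-2-enedioate
Conditions: OsO4 (2 mol %), NaIO4 (4 equiv), 2,6-lutidine (2 equiv), dioxane–H2O (3:1), rt
Reagents that add atoms: osmium tetroxide O=[Os](=O)(=O)=O, reoxidised by sodium periodate [Na+].[O-]I(=O)(=O)=O (source of the ketone oxygen)
Why: Lemieux–Johnson oxidation in which electrophilic OsO4 should dihydroxylate the electron-rich 1,1-disubstituted alkene much faster than the electron-poor fumarate and NaIO4 cleaves the diol as it forms, the lutidine buffer sparing the PMB ether and the base-sensitive keto fumarate.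

Step 5
Reactants: 8 1-tert-butyl 4-methyl (E)-2-[3-(4-methoxybenzyloxy)-2-oxopropyl]but-2-enedioate
Product: 10 tert-butyl 3,5-dihydroxy-4-(4-methoxybenzyloxy)benzoate, via cyclohexenedione 9 (not isolated)
Conditions: KOtBu (3 equiv), degassed THF–tBuOH (10:1), 0.01 M, slow addition of 8 at 0 °C, then 50 °C, Ar; AcOH quench
Reagents that add atoms: none
Why: Intramolecular Claisen (Dieckmann-type) condensation: KOtBu first removes the doubly activated C6–H to give the extended dienolate, tBuOH relays the proton to the small equilibrium share of the alkoxy-side ketone enolate at C4, and this carbon attacks the methyl ester carbonyl C3, which the (E)-alkene holds cis to the ketone arm; methoxide leaves and dione 9 enolises twice to the resorcinol, whose phenoxide makes the sequence irreversible. The closest known reactions are the alkoxide-mediated closure of δ-keto esters to cyclohexane-1,3-diones (as in the Michael–Claisen route to dimedone, where the reacting ketone enolate is likewise the minor, far less acidic carbanion of the molecule) and the base-induced conversion of 5-oxo-2-enoates and 2-pyranones into resorcinols. Ring B closes in a 6-exo-trig (enolexo) acyl substitution, and no stereocentre survives, the C4 centre of 9 being lost on enolisation. C-acylation at C3 has to win over three diversions: closure onto the C1 ester to a five-membered ring is blocked by the tert-butyl group, O-acylation to a 2-pyranone is reopened by the methoxide set free and drains to the same arene, and intermolecular Michael addition is held back by adding 8 slowly to excess base at high dilution, so that no neutral fumarate stands beside the anions. Any (Z)-isomer of 8 equilibrates through the same dienolate and is carried into the product.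

Step 6
Reactants: 10 tert-butyl 3,5-dihydroxy-4-(4-methoxybenzyloxy)benzoate
Product: 11 tert-butyl 3,5-bis(benzyloxy)-4-(4-methoxybenzyloxy)benzoate
Conditions: BnBr (2.5 equiv), K2CO3 (3 equiv), DMF, rt
Reagents that add atoms: benzyl bromide BrCc1ccccc1
Why: Williamson O-benzylation of the two equivalent phenols under mild carbonate conditions to which the ester and the existing ethers are inert.

Step 7
Reactants: 11 tert-butyl 3,5-bis(benzyloxy)-4-(4-methoxybenzyloxy)benzoate
Product: 12 tert-butyl 3,5-bis(benzyloxy)-4-hydroxybenzoate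
Conditions: DDQ (1.5 equiv), CH2Cl2–H2O (18:1), 0 °C to rt
Reagents that add atoms: none
Why: Oxidative cleavage of the 4-methoxybenzyl ether by DDQ (hydride abstraction at the anisylic carbon, then hydrolysis of the oxocarbenium ion), which plain benzyl ethers and the tert-butyl ester should survive.

Step 8
Reactants: 13 3,4,5-tris(benzyloxy)benzoic acid
Product: 14 3,4,5-tris(benzyloxy)benzoyl chloride
Conditions: (COCl)2 (1.5 equiv), DMF (cat.), CH2Cl2, 0 °C to rt; evaporate, use crude
Reagents that add atoms: oxalyl chloride ClC(=O)C(=O)Cl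
Why: Acid chloride formation through Vilsmeier-type activation, which gives only gaseous by-products and leaves the benzyl ethers untouched.

Step 9
Reactants: 12 tert-butyl 3,5-bis(benzyloxy)-4-hydroxybenzoate; 14 3,4,5-tris(benzyloxy)benzoyl chloride
Product: 15 tert-butyl 3,5-bis(benzyloxy)-4-{[3,4,5-tris(benzyloxy)benzoyl]oxy}benzoate
Conditions: Et3N (2 equiv), DMAP (0.2 equiv), CH2Cl2, 0 °C to rt
Reagents that add atoms: none
Why: DMAP-catalysed acylation through the acylpyridinium ion, the acid chloride being chosen because the O4 phenol is flanked by two benzyloxy groups.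

Step 10
Reactants: 15 tert-butyl 3,5-bis(benzyloxy)-4-{[3,4,5-tris(benzyloxy)benzoyl]oxy}benzoate
Product: 16 3,5-bis(benzyloxy)-4-{[3,4,5-tris(benzyloxy)benzoyl]oxy}benzoic acid
Conditions: TFA–CH2Cl2 (1:4), 0 °C to rt
Reagents that add atoms: none
Why: Acidolysis of the tert-butyl ester with loss of isobutene, under which aryl benzyl ethers and the aryl ester should be stable for the short time needed.

Step 11
Reactants: 17 gallic acid
Product: 18 benzyl 3,4,5-trihydroxybenzoate
Conditions: BnBr (1.05 equiv), KHCO3 (1.1 equiv), DMF, rt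
Reagents that add atoms: benzyl bromide BrCc1ccccc1
Why: Chemoselective SN2 alkylation of the carboxylate, since hydrogencarbonate is too weak a base to ionise the phenols.

Step 12
Reactants: 18 benzyl 3,4,5-trihydroxybenzoate
Product: 19 benzyl 7-hydroxy-2,2-diphenyl-1,3-benzodioxole-5-carboxylate
Conditions: Ph2CCl2 (1.3 equiv), neat, 170 °C, short heating under a N2 sweep
Reagents that add atoms: dichlorodiphenylmethane ClC(Cl)(c1ccccc1)c1ccccc1
Why: Diphenylmethylene ketalisation of the vicinal 3,4-diol, the usual catechol protection of gallates, which by symmetry can give only one ketal and leaves exactly the meta hydroxyl free.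

Step 13
Reactants: 16 3,5-bis(benzyloxy)-4-{[3,4,5-tris(benzyloxy)benzoyl]oxy}benzoic acid; 19 benzyl 7-hydroxy-2,2-diphenyl-1,3-benzodioxole-5-carboxylate
Product: 20 benzyl 7-({3,5-bis(benzyloxy)-4-[3,4,5-tris(benzyloxy)benzoyloxy]benzoyl}oxy)-2,2-diphenyl-1,3-benzodioxole-5-carboxylate
Conditions: N,N'-diisopropylcarbodiimide (1.3 equiv), DMAP (0.2 equiv), CH2Cl2, 0 °C to rt
Reagents that add atoms: none
Why: Steglich esterification (carbodiimide activation, DMAP acyl transfer) of the benzoic acid with the single free phenol of 19, which has only one ortho substituent.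

Step 14
Reactants: 20 benzyl 7-({3,5-bis(benzyloxy)-4-[3,4,5-tris(benzyloxy)benzoyloxy]benzoyl}oxy)-2,2-diphenyl-1,3-benzodioxole-5-carboxylate
Product: 21 3-{[3,5-dihydroxy-4-(3,4,5-trihydroxybenzoyloxy)benzoyl]oxy}-4,5-dihydroxybenzoic acid (CNP0317472.0)
Conditions: H2 (1 atm), 10% Pd/C, THF, rt; filtration under Ar, evaporation below 30 °C
Reagents that add atoms: none
Why: Catalytic hydrogenolysis should remove the five benzyl ethers, the benzyl ester and the diphenylmethylene ketal in one operation under neutral aprotic conditions that do not ionise the phenols, which is meant to avoid the base-promoted shift of the ring C galloyl group from O4 to O3 of ring B.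

**Compound list**

1 | 4-methoxybenzyl alcohol | COc1ccc(CO)cc1 | starting material
2 | 3-chloro-2-(chloromethyl)prop-1-ene | C=C(CCl)CCl | starting material
3 | 1-({[2-(chloromethyl)prop-2-en-1-yl]oxy}methyl)-4-methoxybenzene | COc1ccc(COCC(=C)CCl)cc1 | intermediate
4 | tert-butyl diethylphosphonoacetate | CCOP(=O)(OCC)CC(=O)OC(C)(C)C | starting material
5 | tert-butyl 2-(diethoxyphosphoryl)-4-[(4-methoxybenzyloxy)methyl]pent-4-enoate (racemic) | CCOP(=O)(OCC)C(CC(=C)COCc1ccc(OC)cc1)C(=O)OC(C)(C)C | intermediate
6 | methyl glyoxylate | COC(=O)C=O | starting material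
7 | 1-tert-butyl 4-methyl (E)-2-{2-[(4-methoxybenzyloxy)methyl]prop-2-en-1-yl}but-2-enedioate | COC(=O)/C=C(\CC(=C)COCc1ccc(OC)cc1)C(=O)OC(C)(C)C | intermediate
8 | 1-tert-butyl 4-methyl (E)-2-[3-(4-methoxybenzyloxy)-2-oxopropyl]but-2-enedioate | COC(=O)/C=C(\CC(=O)COCc1ccc(OC)cc1)C(=O)OC(C)(C)C | intermediate
9 | tert-butyl 4-(4-methoxybenzyloxy)-3,5-dioxocyclohex-1-ene-1-carboxylate (racemic, transient) | CC(C)(C)OC(=O)C1=CC(=O)C(OCc2ccc(OC)cc2)C(=O)C1 | intermediate (not isolated)
10 | tert-butyl 3,5-dihydroxy-4-(4-methoxybenzyloxy)benzoate | CC(C)(C)OC(=O)c1cc(O)c(OCc2ccc(OC)cc2)c(O)c1 | intermediate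
11 | tert-butyl 3,5-bis(benzyloxy)-4-(4-methoxybenzyloxy)benzoate | CC(C)(C)OC(=O)c1cc(OCc2ccccc2)c(OCc2ccc(OC)cc2)c(OCc2ccccc2)c1 | intermediate
12 | tert-butyl 3,5-bis(benzyloxy)-4-hydroxybenzoate | CC(C)(C)OC(=O)c1cc(OCc2ccccc2)c(O)c(OCc2ccccc2)c1 | intermediate
13 | 3,4,5-tris(benzyloxy)benzoic acid | OC(=O)c1cc(OCc2ccccc2)c(OCc2ccccc2)c(OCc2ccccc2)c1 | starting material
14 | 3,4,5-tris(benzyloxy)benzoyl chloride | ClC(=O)c1cc(OCc2ccccc2)c(OCc2ccccc2)c(OCc2ccccc2)c1 | intermediate
15 | tert-butyl 3,5-bis(benzyloxy)-4-{[3,4,5-tris(benzyloxy)benzoyl]oxy}benzoate | CC(C)(C)OC(=O)c1cc(OCc2ccccc2)c(OC(=O)c2cc(OCc3ccccc3)c(OCc3ccccc3)c(OCc3ccccc3)c2)c(OCc2ccccc2)c1 | intermediate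
16 | 3,5-bis(benzyloxy)-4-{[3,4,5-tris(benzyloxy)benzoyl]oxy}benzoic acid | OC(=O)c1cc(OCc2ccccc2)c(OC(=O)c2cc(OCc3ccccc3)c(OCc3ccccc3)c(OCc3ccccc3)c2)c(OCc2ccccc2)c1 | intermediate
17 | gallic acid | OC(=O)c1cc(O)c(O)c(O)c1 | starting material
18 | benzyl 3,4,5-trihydroxybenzoate | O=C(OCc1ccccc1)c1cc(O)c(O)c(O)c1 | intermediate
19 | benzyl 7-hydroxy-2,2-diphenyl-1,3-benzodioxole-5-carboxylate | O=C(OCc1ccccc1)c1cc(O)c2OC(c3ccccc3)(c3ccccc3)Oc2c1 | intermediate
20 | benzyl 7-({3,5-bis(benzyloxy)-4-[3,4,5-tris(benzyloxy)benzoyloxy]benzoyl}oxy)-2,2-diphenyl-1,3-benzodioxole-5-carboxylate | O=C(OCc1ccccc1)c1cc(OC(=O)c2cc(OCc3ccccc3)c(OC(=O)c3cc(OCc4ccccc4)c(OCc4ccccc4)c(OCc4ccccc4)c3)c(OCc3ccccc3)c2)c2OC(c3ccccc3)(c3ccccc3)Oc2c1 | intermediate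
21 | 3-{[3,5-dihydroxy-4-(3,4,5-trihydroxybenzoyloxy)benzoyl]oxy}-4,5-dihydroxybenzoic acid | O=C(O)c1cc(O)c(O)c(OC(=O)c2cc(O)c(OC(=O)c3cc(O)c(O)c(O)c3)c(O)c2)c1 | target

**Step count**

Total: 14 steps. Longest linear sequence: 11 steps (steps 1–7, 9, 10, 13, 14).

**Steps most likely to fail**

Step 5. The proton may not reach C4 at a useful rate, so that the dienolate either persists or is consumed by intermolecular Michael oligomerisation, or the closure may stop at the 2-pyranone. The fallback keeps the C3–C4 closure but moves it to the saturated oxidation level, where C6 has lost its vinylogous acidity and the alkoxy-side enolate is the most acidic carbanion able to cyclise. It sets out from 8 and rejoins the route at 10.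
- Chemoselective hydrogenation of 8 (H2, Pd/C poisoned with pyridine, EtOAc, PMB ether retained) should give 1-tert-butyl 4-methyl 2-[3-(4-methoxybenzyloxy)-2-oxopropyl]butanedioate F1.
- The classical Claisen closure of this δ-keto ester (KOtBu, THF) should give tert-butyl 4-(4-methoxybenzyloxy)-3,5-dioxocyclohexane-1-carboxylate F2.
- The dianion of F2 (LiN(iPr)2, 2.2 equiv, THF, −78 °C) should be selenenylated by PhSeBr at its more reactive ester α-carbon to give tert-butyl 4-(4-methoxybenzyloxy)-3,5-dioxo-1-(phenylselanyl)cyclohexane-1-carboxylate F3.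
- H2O2 should oxidise F3 to the selenoxide tert-butyl 4-(4-methoxybenzyloxy)-3,5-dioxo-1-(phenylseleninyl)cyclohexane-1-carboxylate F4, which is not isolated; its syn-elimination gives dione 9, and enolisation gives 10.

Step 4. The fumarate alkene may be osmylated beside the allyl ether alkene, or the intermediate diol may lactonise onto the cis methyl ester before periodate cleaves it. The fallback reverses the order of the two operations, so that the oxidant never meets the fumarate. It sets out from 5 and rejoins at 8.
- The same OsO4/NaIO4/2,6-lutidine cleavage applied to 5 should give tert-butyl 2-(diethoxyphosphoryl)-5-(4-methoxybenzyloxy)-4-oxopentanoate F5.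
- Olefination of F5 with 6 under Masamune–Roush conditions (LiCl, iPr2NEt, MeCN) should give 8; the amine base is too weak to hold the acidic keto fumarate as its dienolate.

Step 14. Slow hydrogenolysis of the diphenylmethylene ketal may prolong the contact of the already unmasked ring B with catalyst and solvent, and during that time the ring C galloyl group may drift from O4 to O3. The fallback stages the unmasking. It sets out from 20 and rejoins at 21.
- Acidolysis of the ketal (TFA–H2O–CH2Cl2, rt) should give benzyl 3-({3,5-bis(benzyloxy)-4-[3,4,5-tris(benzyloxy)benzoyloxy]benzoyl}oxy)-4,5-dihydroxybenzoate F6, with the ring B hydroxyls still benzylated.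
- A short hydrogenolysis of the benzyl groups alone (H2, Pd/C, THF) should then give 21.

**Further compounds**

F1 | step 5 | 1-tert-butyl 4-methyl 2-[3-(4-methoxybenzyloxy)-2-oxopropyl]butanedioate (racemic) | COC(=O)CC(CC(=O)COCc1ccc(OC)cc1)C(=O)OC(C)(C)C
F2 | step 5 | tert-butyl 4-(4-methoxybenzyloxy)-3,5-dioxocyclohexane-1-carboxylate | CC(C)(C)OC(=O)C1CC(=O)C(OCc2ccc(OC)cc2)C(=O)C1
F3 | step 5 | tert-butyl 4-(4-methoxybenzyloxy)-3,5-dioxo-1-(phenylselanyl)cyclohexane-1-carboxylate | CC(C)(C)OC(=O)C1([Se]c2ccccc2)CC(=O)C(OCc2ccc(OC)cc2)C(=O)C1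
F4 | step 5 | tert-butyl 4-(4-methoxybenzyloxy)-3,5-dioxo-1-(phenylseleninyl)cyclohexane-1-carboxylate | CC(C)(C)OC(=O)C1([Se](=O)c2ccccc2)CC(=O)C(OCc2ccc(OC)cc2)C(=O)C1
F5 | step 4 | tert-butyl 2-(diethoxyphosphoryl)-5-(4-methoxybenzyloxy)-4-oxopentanoate (racemic) | CCOP(=O)(OCC)C(CC(=O)COCc1ccc(OC)cc1)C(=O)OC(C)(C)C
F6 | step 14 | benzyl 3-({3,5-bis(benzyloxy)-4-[3,4,5-tris(benzyloxy)benzoyloxy]benzoyl}oxy)-4,5-dihydroxybenzoate | O=C(OCc1ccccc1)c1cc(O)c(O)c(OC(=O)c2cc(OCc3ccccc3)c(OC(=O)c3cc(OCc4ccccc4)c(OCc4ccccc4)c(OCc4ccccc4)c3)c(OCc3ccccc3)c2)c1
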